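The numbers of this flask were chosen freely.

Watch the substrate.

- maple: substrate 0.80 M; partner 1.00 equiv; time 20 s
- cedar: substrate 0.80 M; partner 2.00 equiv; time 20 s

    substrate + partner → other mono adduct (k1 = 0.0668 /M/s)
    substrate + single product → side product (k2 = 0.0175 /M/s)
    partner + single product → double product (k3 = 0.0289 /M/s)
    substrate + partner → single product (k4 = 0.0763 /M/s)
    crystals ⇌ single product, rate k5*(cs5 - [single product]) while solid is left; crystals form when [single product] > cs5 (cs5 = 0.69 M, k5 = 1.57 /s)
    single product ⇌ isomer of the product (K6 = 0.12, k6 = 0.519 /s)
    partner + other mono adduct → double product (k7 = 0.0724 /M/s)

- which of the two there is more of at the end, maple (single product / double product)
- which of the two there is more of at the end, cedar (single product / double product)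
- how much single product is there at the end, in percent of the substrate charged: maple
- how much single product is there at the end, in percent of the substrate charged: cedar

- percentages count the substrate that a species holds: one side product counts as two
- single product is meant together with its crystals
- solid, in amounts per volume of the solution: crystals
- run time (maple): 20 s

The steps that make single product, other mono adduct and double product all carry partner as a factor, so partner cancels from their ratios. In this reckoning of my own, the side product is set aside, its constant being smaller than that of partner + single product. The isomer keeps its equilibrium share, because its relaxation half-life of 0.143 s is short against 20 s.

Each flask then moves along one path, and its position is the partner exposure, the running sum of partner concentration over time, against which each step with partner is first-order in its other species. In this reckoning double product draws about level with single product at the crossing exposure: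

crossing exposure = 2.3 / (k1 + k4) = 16.1 M·s

Substrate left there = 10.0 %

Single product there = 32.5 %

Double product there = 33.5 %

Single product there stands at 0.260 M, less than the solubility, so the reckoning counts no crystals.

By this reckoning, for double product to lead in maple, where the charges are equal, the group (k1 + k4) × substrate charge × time has to reach 8.97, but it stands at 2.29. Counting one partner per substrate consumed, and none for the steps to double product:

maple exposure = 8.32 M·s

cedar exposure = 20.5 M·s

By these figures maple stays short of the crossing and cedar passes it. This reckoning ranks the products and gives no committed yields.

The forecast names single product for maple at 26 % and double product for cedar, with single product at 30 %, in cedar on the ground that “the excess partner converts much of the single product and other mono adduct onward”.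

Maple ends with 25.7 % single product and 11.9 % double product, with 31.9 % substrate left. Cedar ends with 30.4 % and 36.7 %, with 7.33 % left, below the crossing share. With the side product still set aside, the remainders of maple and cedar read as exposures of 7.99 M·s and 18.3 M·s, in that order. The neighbour of maple with 2.50 equiv of partner reckons to 27.5 M·s, past 16.1 M·s. Its run leaves 3.18 % substrate, an exposure of 24.1 M·s, and ends with 48.7 % double product over 28.3 % single product.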